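**Retrosynthetic overview**

- Ring A of the bibenzyl is numbered C1(OMe), C2(H), C3(CH2CH2Ar), C4(H), C5(OH), C6(CH2Ar'); it is the only ring that is built, and the two hydroxyphenyl rings arrive intact from benzyl halides.
- The strategy rests on this feature: C5(OH)–C6(benzyl)–C1(OMe)–C2(H) is a 2-benzylacetoacetate unit at the dienol ether level, and C3(chain)–C4(H) is an alkyne carrying a temporary carboxyl on C4.
- Key disconnection: bonds C2–C3 and C4–C5, leading to a 1-silyloxy-1,3-dimethoxydiene and a benzyl 5-arylpent-2-ynoate ([4+2] cycloaddition with aromatisation).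
- Diene: methyl acetoacetate, C-benzylation, methyl enol ether, γ-deprotonation and O-silylation. Ynoate: 3-benzyloxybenzyl bromide plus lithiated 1-(trimethylsilyl)propyne, desilylation, carboxylation with benzyl chloroformate.
- Endgame: one hydrogenolysis removes all three benzyl groups (two ethers and the ester), then thermal decarboxylation at C4.

Key step: step 7

Assumption: the target has no stereogenic element (it is achiral), so the demand for a single enantiomer is met without any stereocontrol.

**Route**

Step 1
Reactants: 1 methyl acetoacetate; 2 4-(benzyloxy)benzyl chloride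
Product: 4 methyl 2-[4-(benzyloxy)benzyl]-3-oxobutanoate (racemic), via sodium enolate 3 (not isolated)
Conditions: 1 (1.5 equiv), NaH (1.4 equiv), THF, 0 °C; then 2 (1.0 equiv), NaI (cat.), reflux
Reagents that add atoms: none
Why: Acetoacetic ester C-alkylation (SN2 of the stabilised sodium enolate on a reactive p-alkoxybenzyl halide with iodide catalysis), in which excess enolate suppresses dialkylation; the new stereocentre is racemic and is erased in step 2.

Step 2
Reactants: 4 methyl 2-[4-(benzyloxy)benzyl]-3-oxobutanoate
Product: 6 methyl 2-[4-(benzyloxy)benzyl]-3-methoxybut-2-enoate (E/Z mixture), via dimethyl ketal 5 (not isolated)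
Conditions: HC(OMe)3 (3 equiv), conc. H2SO4 (cat.), MeOH, 60 °C; then volatiles distilled off (bath to 110 °C); Et3N quench
Reagents that add atoms: trimethyl orthoformate COC(OC)OC
Why: Acid-catalysed ketalisation with the orthoformate followed by elimination of methanol is the standard preparation of 3-methoxy-2-enoates; any deconjugated CH2=C(OMe) isomer gives the same dienolate in step 3, and the aryl benzyl ether tolerates catalytic acid.

Step 3
Reactants: 6 methyl 2-[4-(benzyloxy)benzyl]-3-methoxybut-2-enoate
Product: 8 2-[4-(benzyloxy)benzyl]-1,3-dimethoxy-1-(trimethylsilyloxy)buta-1,3-diene (E/Z mixture at C1=C2), via lithium dienolate 7 (not isolated)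
Conditions: LDA (1.15 equiv), THF, −78 °C; then TMSCl (1.3 equiv), −78 °C to rt; pentane trituration, filtration under Ar, used crude
Reagents that add atoms: chlorotrimethylsilane C[Si](C)(C)Cl
Why: Kinetic γ-deprotonation of the β-methoxy enoate gives the extended ester dienolate, which is O-silylated to the silyl ketene acetal (the standard preparation of Brassard-type dienes, known for 2-alkyl congeners).

Step 4
Reactants: 9 1-(trimethylsilyl)propyne; 10 3-(benzyloxy)benzyl bromide
Product: 12 {4-[3-(benzyloxy)phenyl]but-1-yn-1-yl}trimethylsilane, via silylpropargyl lithium 11 (not isolated)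
Conditions: 9 (1.3 equiv), n-BuLi (1.25 equiv), TMEDA, THF, −78 to −20 °C; then 10, −78 °C to rt
Reagents that add atoms: none
Why: Lithiated 1-(trimethylsilyl)propyne is alkylated at its propargylic carbon by the benzylic bromide (SN2), the silyl group suppressing allene formation and masking the alkyne terminus.

Step 5
Reactants: 12 {4-[3-(benzyloxy)phenyl]but-1-yn-1-yl}trimethylsilane
Product: 13 1-(benzyloxy)-3-(but-3-yn-1-yl)benzene
Conditions: K2CO3 (cat.), MeOH/THF, rt
Reagents that add atoms: none
Why: Carbonate-catalysed methanolysis of the alkynyl C–Si bond is the standard protodesilylation of TMS-alkynes and leaves the ether untouched.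

Step 6
Reactants: 13 1-(benzyloxy)-3-(but-3-yn-1-yl)benzene; 14 benzyl chloroformate
Product: 16 benzyl 5-[3-(benzyloxy)phenyl]pent-2-ynoate, via lithium acetylide 15 (not isolated)
Conditions: n-BuLi (1.05 equiv), THF, −78 °C; then 14 (1.3 equiv), −78 to 0 °C
Reagents that add atoms: none
Why: Acylation of a lithium acetylide with a chloroformate is the standard route to alk-2-ynoates; the benzyl ester is chosen so that the later hydrogenolysis frees the acid without saponifying a hindered salicylate.

Step 7
Reactants: 8 2-[4-(benzyloxy)benzyl]-1,3-dimethoxy-1-(trimethylsilyloxy)buta-1,3-diene; 16 benzyl 5-[3-(benzyloxy)phenyl]pent-2-ynoate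
Product: 18 benzyl 3-[4-(benzyloxy)benzyl]-6-{2-[3-(benzyloxy)phenyl]ethyl}-2-hydroxy-4-methoxybenzoate, via cyclohexadiene ketal cycloadduct 17 (not isolated)
Conditions: 8 (2.5 equiv), toluene (ca. 2 M), sealed tube, 120 °C, Ar; then 1 M HCl, THF, rt
Reagents that add atoms: none
Why: The electron-rich silyl ketene acetal diene 8 adds across the electron-poor triple bond of 16 in a thermal, strongly asynchronous [4+2] cycloaddition (at the ionic extreme a Michael addition followed by ring closure), the reaction type established for 1-alkoxy-1-silyloxy-3-alkoxybutadienes with acetylenic esters. Ring A is closed in the six-membered cycloaddition mode by forming C2–C3 (diene CH2 terminus to the ynoate β-carbon) and C4–C5 (ketene acetal carbon to the ynoate α-carbon), which gives the 1,4-cyclohexadiene ketal 17. Acidic work-up cleaves the O–Si bond, the hemiketal expels methanol and the ring enolises, so the acetal carbon ends as the ester-chelated phenol C5–OH and the diene C3 methoxy as the C1–OMe. No stereocentre is created in 18, since the ketal centre of 17 is destroyed on aromatisation and the E/Z geometry of 8 is irrelevant. The selectivity needed is regiochemical: the largest HOMO coefficient of 8 lies on its unsubstituted CH2 terminus and the largest LUMO coefficient of 16 on the β-carbon carrying the arylethyl chain, which places the chain para to the benzyl group. An excess of 8 is used to offset its thermal and hydrolytic lability in this hindered pairing.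

Step 8
Reactants: 18 benzyl 3-[4-(benzyloxy)benzyl]-6-{2-[3-(benzyloxy)phenyl]ethyl}-2-hydroxy-4-methoxybenzoate
Product: 19 2-hydroxy-3-(4-hydroxybenzyl)-6-[2-(3-hydroxyphenyl)ethyl]-4-methoxybenzoic acid
Conditions: H2 (1 atm), 10% Pd/C, EtOAc/MeOH, rt; filtration, evaporation below 30 °C
Reagents that add atoms: none
Why: Palladium-catalysed hydrogenolysis cleaves both aryl benzyl ethers and the benzyl ester in one operation, while the diarylmethane, the bibenzyl and the aryl methyl ether are inert.

Step 9
Reactants: 19 2-hydroxy-3-(4-hydroxybenzyl)-6-[2-(3-hydroxyphenyl)ethyl]-4-methoxybenzoic acid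
Product: 20 2-(4-hydroxybenzyl)-5-[2-(3-hydroxyphenyl)ethyl]-3-methoxyphenol
Conditions: degassed DMF, 130 °C, Ar
Reagents that add atoms: none
Why: Thermal protodecarboxylation of a β-resorcylic-type acid proceeds by ipso-protonation through its keto tautomer, assisted by the ortho-OH and para-OMe donors, and removes the carbon that served only to activate the alkyne.

**Compound list**

1 | methyl acetoacetate | COC(=O)CC(C)=O | starting material
2 | 4-(benzyloxy)benzyl chloride | ClCc1ccc(OCc2ccccc2)cc1 | starting material
3 | sodium enolate of methyl acetoacetate (not isolated) | COC(=O)C=C(C)[O-].[Na+] | intermediate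
4 | methyl 2-[4-(benzyloxy)benzyl]-3-oxobutanoate (racemic) | COC(=O)C(Cc1ccc(OCc2ccccc2)cc1)C(C)=O | intermediate
5 | methyl 2-[4-(benzyloxy)benzyl]-3,3-dimethoxybutanoate (racemic, not isolated) | COC(=O)C(Cc1ccc(OCc2ccccc2)cc1)C(C)(OC)OC | intermediate
6 | methyl 2-[4-(benzyloxy)benzyl]-3-methoxybut-2-enoate (E/Z mixture) | COC(=O)C(Cc1ccc(OCc2ccccc2)cc1)=C(C)OC | intermediate
7 | lithium 2-[4-(benzyloxy)benzyl]-1,3-dimethoxybuta-1,3-dien-1-olate (not isolated) | C=C(OC)C(Cc1ccc(OCc2ccccc2)cc1)=C(OC)[O-].[Li+] | intermediate
8 | 2-[4-(benzyloxy)benzyl]-1,3-dimethoxy-1-(trimethylsilyloxy)buta-1,3-diene (E/Z mixture) | C=C(OC)C(Cc1ccc(OCc2ccccc2)cc1)=C(OC)O[Si](C)(C)C | intermediate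
9 | 1-(trimethylsilyl)propyne | CC#C[Si](C)(C)C | starting material
10 | 3-(benzyloxy)benzyl bromide | BrCc1cccc(OCc2ccccc2)c1 | starting material
11 | 3-(trimethylsilyl)prop-2-yn-1-yllithium (not isolated) | [Li]CC#C[Si](C)(C)C | intermediate
12 | {4-[3-(benzyloxy)phenyl]but-1-yn-1-yl}trimethylsilane | C[Si](C)(C)C#CCCc1cccc(OCc2ccccc2)c1 | intermediate
13 | 1-(benzyloxy)-3-(but-3-yn-1-yl)benzene | C#CCCc1cccc(OCc2ccccc2)c1 | intermediate
14 | benzyl chloroformate | O=C(Cl)OCc1ccccc1 | starting material
15 | lithium 4-[3-(benzyloxy)phenyl]but-1-yn-1-ide (not isolated) | [Li]C#CCCc1cccc(OCc2ccccc2)c1 | intermediate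
16 | benzyl 5-[3-(benzyloxy)phenyl]pent-2-ynoate | O=C(OCc1ccccc1)C#CCCc1cccc(OCc2ccccc2)c1 | intermediate
17 | benzyl 5-[4-(benzyloxy)benzyl]-2-{2-[3-(benzyloxy)phenyl]ethyl}-4,6-dimethoxy-6-(trimethylsilyloxy)cyclohexa-1,4-diene-1-carboxylate (racemic, not isolated) | COC1=C(Cc2ccc(OCc3ccccc3)cc2)C(OC)(O[Si](C)(C)C)C(C(=O)OCc2ccccc2)=C(CCc2cccc(OCc3ccccc3)c2)C1 | intermediate
18 | benzyl 3-[4-(benzyloxy)benzyl]-6-{2-[3-(benzyloxy)phenyl]ethyl}-2-hydroxy-4-methoxybenzoate | O=C(OCc1ccccc1)c1c(CCc2cccc(OCc3ccccc3)c2)cc(OC)c(Cc2ccc(OCc3ccccc3)cc2)c1O | intermediate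
19 | 2-hydroxy-3-(4-hydroxybenzyl)-6-[2-(3-hydroxyphenyl)ethyl]-4-methoxybenzoic acid | O=C(O)c1c(CCc2cccc(O)c2)cc(OC)c(Cc2ccc(O)cc2)c1O | intermediate
20 | 2-(4-hydroxybenzyl)-5-[2-(3-hydroxyphenyl)ethyl]-3-methoxyphenol | COc1cc(CCc2cccc(O)c2)cc(O)c1Cc1ccc(O)cc1 | target

**Step count**

Total steps: 9. Longest linear sequence: 6 steps (1, 2, 3, 7, 8, 9; the ynoate branch 4, 5, 6, 7, 8, 9 is equally long).

**Steps most likely to fail**

Step 7. The cycloaddition of the tetrasubstituted diene with an alkyl-substituted ynoate may be too slow at temperatures the diene tolerates, so that silyl migration or protodesilylation of 8 wins over C–C bond formation. The fallback sets out from 13 and 8 and returns to the route at 19; it replaces the ester by a stronger activating group.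
- Alkyne 13 would be deprotonated (n-BuLi, THF, −78 °C) and formylated with DMF (inverse quench into aqueous KH2PO4) to give 5-[3-(benzyloxy)phenyl]pent-2-ynal F1, a much more reactive dienophile.
- Cycloaddition of F1 with 8 at rt to 50 °C and the same acidic work-up should give 3-[4-(benzyloxy)benzyl]-6-{2-[3-(benzyloxy)phenyl]ethyl}-2-hydroxy-4-methoxybenzaldehyde F2.
- Pinnick oxidation (NaClO2, NaH2PO4, 2-methyl-2-butene, t-BuOH/H2O) should give 3-[4-(benzyloxy)benzyl]-6-{2-[3-(benzyloxy)phenyl]ethyl}-2-hydroxy-4-methoxybenzoic acid F3.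
- Hydrogenolysis of F3 under the conditions of step 8 gives 19.

Step 3. C-silylation of the dienolate in place of O-silylation, or hydrolytic loss of the silyl group while the labile ketene acetal is isolated, may prevent clean delivery of the diene. The fallback sets out from 6 (through its lithium dienolate 7) and 16 and returns at 18. It is an anionic tandem vinylogous Michael addition and Claisen closure that needs no silyl diene. Dienolate 7, generated with LDA at −78 °C, would be treated directly with 16 (THF, −78 °C to rt). γ-Attack on the ynoate β-carbon, closure of the resulting allenolate onto the methyl ester with loss of methoxide, and enolisation should give 18 in one flask. No new isolated compound arises.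

Step 2. Incomplete ketalisation of the hindered α-substituted β-keto ester, or acid-induced retro-Claisen deacetylation under forcing conditions, may limit the supply of the enol ether. The fallback sets out from 4 and 16 and returns at 18; it postpones the O-methylation until after ring formation.
- Keto ester 4 would be O-silylated (TMSCl, Et3N, hexane, rt) to methyl 2-[4-(benzyloxy)benzyl]-3-(trimethylsilyloxy)but-2-enoate F4.
- F4 would be converted (LDA, THF, −78 °C; TMSCl) into 2-[4-(benzyloxy)benzyl]-1-methoxy-1,3-bis(trimethylsilyloxy)buta-1,3-diene F5.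
- Cycloaddition of F5 with 16 under the conditions of step 7 should give benzyl 3-[4-(benzyloxy)benzyl]-6-{2-[3-(benzyloxy)phenyl]ethyl}-2,4-dihydroxybenzoate F6.
- Methylation of F6 (MeI, K2CO3, acetone) should be selective for the 4-OH because the 2-OH is held in a hydrogen bond to the ester carbonyl, and gives 18.

**Further compounds**

F1 | step 7 | 5-[3-(benzyloxy)phenyl]pent-2-ynal | O=CC#CCCc1cccc(OCc2ccccc2)c1
F2 | step 7 | 3-[4-(benzyloxy)benzyl]-6-{2-[3-(benzyloxy)phenyl]ethyl}-2-hydroxy-4-methoxybenzaldehyde | O=Cc1c(CCc2cccc(OCc3ccccc3)c2)cc(OC)c(Cc2ccc(OCc3ccccc3)cc2)c1O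
F3 | step 7 | 3-[4-(benzyloxy)benzyl]-6-{2-[3-(benzyloxy)phenyl]ethyl}-2-hydroxy-4-methoxybenzoic acid | O=C(O)c1c(CCc2cccc(OCc3ccccc3)c2)cc(OC)c(Cc2ccc(OCc3ccccc3)cc2)c1O
F0 | step 3 | none | none
F4 | step 2 | methyl 2-[4-(benzyloxy)benzyl]-3-(trimethylsilyloxy)but-2-enoate | COC(=O)C(Cc1ccc(OCc2ccccc2)cc1)=C(C)O[Si](C)(C)C
F5 | step 2 | 2-[4-(benzyloxy)benzyl]-1-methoxy-1,3-bis(trimethylsilyloxy)buta-1,3-diene | C=C(O[Si](C)(C)C)C(Cc1ccc(OCc2ccccc2)cc1)=C(OC)O[Si](C)(C)C
F6 | step 2 | benzyl 3-[4-(benzyloxy)benzyl]-6-{2-[3-(benzyloxy)phenyl]ethyl}-2,4-dihydroxybenzoate | O=C(OCc1ccccc1)c1c(CCc2cccc(OCc3ccccc3)c2)cc(O)c(Cc2ccc(OCc3ccccc3)cc2)c1O
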